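The runs are calculated with made-up constants.

The leftover of the elm run puzzled me: its opening pace, a pseudo-first-order constant k = 0.0378 h⁻¹ over the first 19 h, should have left 0.00612 M of starting material (concentration S) at 74 h, yet the readings left 0.0103 M, more.

| flask | starting material | free catalyst | time |
|---|---|---|---|
| elm | 0.100 M | 0.00500 M |  |
| larch | 0.0600 M | 0.00500 M |  |
| oak | 0.100 M | 0.00250 M |  |
| maple | 0.0250 M | 0.00500 M | 74 h |

| elm run: time / h | elm run: [product] / M | larch run: time / h | larch run: [product] / M | oak run: time / h | oak run: [product] / M |
|---|---|---|---|---|---|
| 3.3 | 0.0122 | 3.3 | 0.0076 | 3.3 | 0.0039 |
| 10 | 0.0309 | 10 | 0.0182 | 10 | 0.0164 |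
| 19 | 0.0512 | 19 | 0.0287 | 19 | 0.0270 |
| 30 | 0.0674 | 30 | 0.0394 | 30 | 0.0397 |
| 43 | 0.0791 | 43 | 0.0463 | 43 | 0.0502 |
| 58 | 0.0858 | 58 | 0.0519 | 58 | 0.0625 |
| 74 | 0.0897 | 74 | 0.0508 | 74 | 0.0701 |

(each reading ± 0.001 M)

- Overall: starting material -> product, with free catalyst as catalyst.
- Constant volume, constant temperature.
- A reading of a species includes what of it is bound.
- An order is taken over about fifteen percent of the charge, up and down.

1. apparent order in [starting material] of the starting rate, round the charge of the elm run (the rate where two percent of its starting material have turned into product) (one fixed amount of product, the same in the runs compared)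
2. apparent order in [free catalyst] of the starting rate, round the charge of the elm run (the rate where two percent of its starting material have turned into product)
3. the larch run starts with 0.0400 M less of starting material than the elm run, and with no product. Compared where both hold the same amount of starting material, once fifteen percent of what the larch run was charged with has turned into product, is the larch run faster, slower or alike (within a tenth)?
4. product in the maple run at 74 h, as a share of the starting material charged
5. which of these the readings show (the catalyst dies in pairs / the product binds the substrate / the catalyst wakes slowly / a little impurity takes part of the catalyst at once / nothing beyond the main steps)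

I went through the elm run in slow motion, taking S as charge minus product. I worked out two measures for each stretch: the first-order constant, and the slope of the reciprocal of S against time, which stays level if the rate goes as the square of S.

| Elm stretch | First-order constant | Slope of reciprocal S |
|---|---|---|
| start to 19 h | 0.0378 h⁻¹ | 0.552 L mol⁻¹ h⁻¹ |
| 43 h to 58 h | 0.0258 h⁻¹ | 1.51 L mol⁻¹ h⁻¹ |
| 58 h to 74 h | 0.0201 h⁻¹ | 1.67 L mol⁻¹ h⁻¹ |

From the first stretch of the elm run to the last the first-order constant sags, while over the two late stretches the slope of the reciprocal holds roughly level. So I read the tail of the elm run as second order, with g = 1.59 L mol⁻¹ h⁻¹ taken from 43 h to 74 h, a reading that one standard deviation of the last point moves by 0.304 L mol⁻¹ h⁻¹.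

Setting k times S equal to g times the square of S gives S× = k/g = 0.0238 M, the crossover concentration, as read from the elm run, at which the first-order law hands over to the second-order one. The elm run passed it between 30 h and 43 h, holding 0.0326 M and then 0.0209 M.

The maple run has the catalyst charge of the elm run and opens at 0.0250 M, about level with S×, so I treated it as second order throughout. The reciprocal of S then grows by g per hour, and I committed to 74.6% of the charge as product at 74 h.

The forecast gave 0.98 for the order in starting material, 1.15 for the order in free catalyst, alike for the comparison, 90% for the maple run, and "a little impurity takes part of the catalyst at once" for the diagnosis. It read the same tail differently from me: “tail off late, near 90% conversion, perhaps through slight reversibility”.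

The simulation gave 0.91, 1.1, alike, 76.7% and "a little impurity takes part of the catalyst at once".

    free catalyst + starting material ⇌ catalyst-substrate complex, settled at all times (59.50 L mol⁻¹)
    catalyst-substrate complex + starting material ⇌ doubly bound catalyst, settled at all times (4.330 L mol⁻¹)
    doubly bound catalyst → product + catalyst-substrate complex (3.600 h⁻¹)
    free catalyst + impurity → spent catalyst

The maple run opened at 0.0250 M, with S× at 0.0238 M, and ended at 76.7%, which is 2.1 percentage points above my reckoning and 13 points under the forecast. The impurity lifts the order in free catalyst to 1.1 from 0.95, but it is not the reason for the distance from the forecast, since the maple run without it gives 79.3% against 76.7%. The larch run holds 0.0300 M when half of its charge has turned, still above S×, and the first-order half-time from k is 18.3 h against the 18.7 h of the larch run.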